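L cannot be leaving the zeta run one for one with J, for that run lost 95.1% of its L by 30.0 min, more than the 74.0% that its J charge could match.

| flask | L | J | remark | time |
|---|---|---|---|---|
| gamma | 1 M | 1.1 M | the very flask that is asked about, followed so far |  |
| zeta | 1 M | 0.74 M | run made earlier |  |
| flask | 1.0 M | 1.10 M |  | 80 min |

| run | time / min | L / % | X / % |
|---|---|---|---|
| gamma | 2.50 | 45.4 | 2.6 |
| gamma | 4.00 | 34.2 | 3.7 |
| gamma | 8.00 | 19.4 | 5.6 |
| gamma | 12.0 | 14.2 | 6.6 |
| gamma | 20.0 | 7.8 | 7.4 |
| gamma | 30.0 | 4.1 | 7.4 |
| zeta | 2.00 | 51.8 | 2.1 |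
| zeta | 6.00 | 25.8 | 3.7 |
| zeta | 12.0 | 14.0 | 3.9 |
| zeta | 20.0 | 8.3 | 5.1 |
| zeta | 25.0 | 6.1 | 5.4 |
| zeta | 30.0 | 4.9 | 5.2 |

(readings scatter by 0.5 percentage points)

- amount of L at 80 min, in percent of the L charged
- amount of X at 80 min, in percent of the L charged
- amount of G at 80 min, in percent of the L charged

The gamma run, which is this flask followed so far, differs from zeta in its J charge, yet at 12.0 min L reads 14.2% in gamma and 14.0% in zeta. X parts them: at 30.0 min it reads 7.4% in gamma and 5.2% in zeta. If each X holds one J, the X read in gamma holds 6.73% of the J charged, so J can be frozen at its charge and the making of X treated as pseudo-first-order in L. Both J charges then face the same L curve, and the same share of each should turn into X. Zeta gives 7.03%, and the mean, 6.88%, is the capture y, the share of J's charge standing as X at the last reading. X in zeta therefore reads lower at the last reading, its J charge being smaller.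

The reckoning here multiplies y by the equivalents of J and puts X at 7.56% at 80 min. In gamma X reads 7.4% at both 20.0 min and 30.0 min while L falls from 7.8% to 4.1%, so X seems to have an exit. Taking G as that exit, this reckoning puts G below the same figure.

The forecast gave L 0.4%, X 7.8% and G 91%, with “G is taken as the balance”, and there the two part.

The simulation gives L 0.968%, X 6.67% and G 3.34%.

    2 L → D (k = 0.220 M⁻¹ min⁻¹)
    L + J → X (k = 0.0180 M⁻¹ min⁻¹)
    J + X → G (k = 0.00630 M⁻¹ min⁻¹)
    L + X → Q (k = 0.0650 M⁻¹ min⁻¹)
    L → Z (k = 1.30 × 10⁻⁴ min⁻¹)

At 80.0 min this flask holds D at 84.8% of the L charged, each D counted as two, while J keeps 86.0% of its charge. X stands 0.89 percentage points under y times the equivalents, and G is less than that reckoned figure. A neighbouring flask differs in its J charge, 0.28 M, so the same reckoning gives it X at 1.93% with G below that; at 80.0 min that neighbour holds X at 2.57% and G at 0.272%.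

All runs were generated by integration on assumed constants; noise was put on by code.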